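The runs stem from a simulated flask for an exercise; scatter was added.

- You have 3 questions on one flask, and I reckon them through one time constant.

the same everywhere: racemization catalyst 0.20 mM

| run | left-handed substrate | right-handed substrate | reagent | remark | time |
|---|---|---|---|---|---|
| delta | 0.10 M | 0.10 M | 0.20 M | the very flask that is asked about, followed so far |  |
| alpha | 0.050 M | 0.050 M | 0.20 M | run made earlier |  |
| flask | 0.10 M | 0.10 M | 0.200 M |  | 20 h |

| run | time / h | left-handed substrate / % | right-handed substrate / % | left-handed product / % |
|---|---|---|---|---|
| delta | 0.333 | 49.8 | 49.6 | 1.2 |
| delta | 0.500 | 49.8 | 49.6 | 1.5 |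
| delta | 0.667 | 49.2 | 49.5 | 1.0 |
| delta | 1.00 | 48.2 | 49.8 | 1.3 |
| delta | 1.50 | 47.8 | 48.4 | 3.2 |
| delta | 2.50 | 46.0 | 48.3 | 4.3 |
| delta | 4.00 | 44.0 | 47.4 | 5.7 |
| alpha | 1.00 | 48.8 | 48.0 | 1.3 |
| alpha | 1.50 | 47.4 | 48.8 | 2.0 |
| alpha | 2.50 | 47.6 | 47.9 | 3.9 |
| alpha | 4.00 | 44.2 | 47.2 | 6.1 |
| alpha | 6.00 | 41.7 | 45.7 | 8.6 |
| alpha | 10.0 | 38.4 | 41.6 | 13.8 |
| alpha | 15.0 | 33.6 | 39.9 | 18.0 |

(scatter of a reading: 0.5 percentage points)

- part of the left-handed substrate and right-handed substrate charged together that has reacted at 20 h
- excess of left-handed product over right-handed product in the product at 20 h
- excess of right-handed substrate over left-handed substrate among what is left of the two at 20 h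

- reagent is single-handed; left-handed substrate and right-handed substrate are mirror images of each other, charged as a racemate, each of them at the stated concentration
- an excess is the difference of the two amounts in percent of their sum
- an excess is below zero if the other one leads
- the handed part of reagent does not stay in what it makes, so the products of the two hands are mirror images too

- At 4.00 h the delta and alpha runs have each lost 8.60% of their substrates, although delta holds twice the substrate, so I take the step as first order in substrate.
- Both runs have the same reagent charge, so first order in reagent is my assumption, not a reading.
- The alpha run has lost 26.5% at 15.0 h. With first order in each, the log of reagent share left over substrate share left grows in proportion to the surplus of reagent over substrate, divided by the substrate charge, times elapsed time over the time constant.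
- That gives the time constant, one over the rate constant times the two substrates' joint charge in the flask asked about, as 45.3 h.
- In this flask reagent (0.200 M) equals the two substrates together (0.200 M), so the part reacted is t/(t+τ), which is 30.7% at 20 h.
- In the alpha run left-handed product is 0.679 of the product, so the accumulated ratio of left-handed to right-handed product at that reading is near 2.12, and I put the product excess at 35.8%. In this flask that is a product gap of 11 percentage points.
- My weak link was to let that whole gap stay in the substrates, which gives 15.9%. But the alpha run's substrates differ by 6.3 points, less than its product gap of 9.5 points. Keeping that reading's share of 0.663 gives 10.5%.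
- The forecast says 31.5% (29% to 35%), 36% (32% to 40%) and 8% (5.5% to 11%), on the grounds of “no true dynamic resolution”. Its last number is lower than mine.

    left-handed substrate + racemization catalyst ⇌ right-handed substrate + racemization catalyst, rate k1*[racemization catalyst]*[left-handed substrate] forward; the back reaction follows from the equilibrium constant (k = 740 M⁻¹ h⁻¹)
    racemization catalyst → spent catalyst B (k = 0.0650 h⁻¹)
    reagent + right-handed substrate → right-handed product (k = 0.0690 M⁻¹ h⁻¹)
    reagent + racemization catalyst → spent catalyst A (k = 0.670 M⁻¹ h⁻¹)
    reagent + left-handed substrate → left-handed product (k = 0.160 M⁻¹ h⁻¹)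

The flask gives 30.9% reacted, a product excess of 35.6% and a substrate excess of 10.5%, which stands above the forecast's 8%, just under the 11% that ends its range. In this flask the racemization catalyst stands at 15.6% of its charge at 10.0 h and 2.99% at 20.0 h. The time constant of 45.3 h puts reagent at 81.9% of its charge at 10.0 h, and this flask holds 81.5%. In the neighbour flask with 0.50 M of reagent, the share ratio reaches 1.94, which means 61.1% reacted, and that flask holds 59.9%.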